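**Plan**
1. Retrosynthesis: remove the two MOM groups and the C2' O-methyl group; re-form the C4–O(C2') bond, which shows the target as a ring-opened cis-pterocarpan; cut O1–C2 (aryl ether), then C3–C4, then the benzyl ether between the C2' oxygen of ring B and the ring A benzyl group, then C5'–C(quaternary).
2. Enabling feature: ring B carries an oxygen on C2', ortho to C1', the carbon that holds C3. As a benzyl ether this oxygen holds the C4 methylene (benzylic to ring A, para to the C7 oxygen, alpha to oxygen) 1,5 to a donor/acceptor carbene at C3 (ring B as donor, the C2 ester as acceptor).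
3. Forward: ring B is dressed (MOM, bromination, reverse prenylation), joined to ring A through the C2' oxygen and taken to the diazo ester. The temporary dihydrofuran ring closes first (C3–C4), the pyran ring second (O1–C2). The temporary C4–O bond is then cleaved reductively, the freed C2' hydroxyl is methylated and the MOM groups are removed.
4. Stereochemistry: C3, the only stereocenter of the target, is set in the C–H insertion by the chiral dirhodium carboxylate. The cis C4 centre formed with it serves the ring fusion and disappears when the C4–O bond is cleaved.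

Key step: step 9

Assumption: the (R)-configured tert-leucinate dirhodium catalyst is taken to give the (2S,3R) series drawn here; if the sense of induction is the opposite, the mirror-image catalyst is used and nothing else changes.

Step 1
Reactants: 1 2-bromo-4-hydroxybenzaldehyde
Product: 2 2-bromo-4-(methoxymethoxy)benzaldehyde
Conditions: MOMCl, i-Pr2NEt, CH2Cl2, 0 °C to rt
Reagents that add atoms: chloromethyl methyl ether (COCCl)
Why: O-alkylation of the phenol with the chloromethyl ether (Williamson-type acetal formation) masks the future C7 hydroxyl as a MOM ether that is stable to base, hydride, carbenes and dissolving metal.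

Step 2
Reactants: 2 2-bromo-4-(methoxymethoxy)benzaldehyde
Product: 3 [2-bromo-4-(methoxymethoxy)phenyl]methanol
Conditions: NaBH4, MeOH, 0 °C
Reagents that add atoms: none
Why: Chemoselective borohydride reduction of the aldehyde should give the benzylic alcohol whose CH2 becomes C4, leaving the aryl bromide and the acetal untouched.

Step 3
Reactants: 4 1-(2,3-dihydroxy-4-methoxyphenyl)ethanone
Product: 5 1-[2-hydroxy-4-methoxy-3-(methoxymethoxy)phenyl]ethanone
Conditions: MOMCl (1.05 equiv), i-Pr2NEt, CH2Cl2, 0 °C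
Reagents that add atoms: chloromethyl methyl ether (COCCl)
Why: The C2' hydroxyl is held in a hydrogen bond to the ketone, so the MOM protection (Williamson-type) should take place only at the free C3' hydroxyl.

Step 4
Reactants: 5 1-[2-hydroxy-4-methoxy-3-(methoxymethoxy)phenyl]ethanone
Product: 6 1-[5-bromo-2-hydroxy-4-methoxy-3-(methoxymethoxy)phenyl]ethanone
Conditions: NBS, MeCN, 0 °C
Reagents that add atoms: N-bromosuccinimide (O=C1CCC(=O)N1Br)
Why: Electrophilic aromatic bromination should go para to the free phenol and ortho to the methoxy group, which is the only doubly activated open position (C5').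

Step 5
Reactants: 6 1-[5-bromo-2-hydroxy-4-methoxy-3-(methoxymethoxy)phenyl]ethanone; 7 4,4,5,5-tetramethyl-2-(3-methylbut-2-en-1-yl)-1,3,2-dioxaborolane
Product: 8 1-[2-hydroxy-4-methoxy-3-(methoxymethoxy)-5-(2-methylbut-3-en-2-yl)phenyl]ethanone
Conditions: Pd(OAc)2 (cat.), bulky dialkylbiarylphosphine (gamma-selective ligand), K3PO4, THF/H2O, 40 °C
Reagents that add atoms: none
Why: Suzuki–Miyaura coupling in which the allylboronate transmetalates with allyl transposition and a bulky ligand forces reductive elimination before the allyl group isomerizes, so that the tertiary carbon is joined to C5' as the 1,1-dimethylallyl group.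

Step 6
Reactants: 8 1-[2-hydroxy-4-methoxy-3-(methoxymethoxy)-5-(2-methylbut-3-en-2-yl)phenyl]ethanone; 3 [2-bromo-4-(methoxymethoxy)phenyl]methanol
Product: 9 1-[2-[[2-bromo-4-(methoxymethoxy)phenyl]methoxy]-4-methoxy-3-(methoxymethoxy)-5-(2-methylbut-3-en-2-yl)phenyl]ethanone
Conditions: PPh3, DIAD, THF, 0 °C to rt
Reagents that add atoms: none
Why: Mitsunobu etherification should alkylate the acidic chelated phenol with the primary benzylic alcohol under neutral conditions and so place the future C4 on the C2' oxygen.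

Step 7
Reactants: 9 1-[2-[[2-bromo-4-(methoxymethoxy)phenyl]methoxy]-4-methoxy-3-(methoxymethoxy)-5-(2-methylbut-3-en-2-yl)phenyl]ethanone
Product: 11 methyl 2-[2-[[2-bromo-4-(methoxymethoxy)phenyl]methoxy]-4-methoxy-3-(methoxymethoxy)-5-(2-methylbut-3-en-2-yl)phenyl]-2-oxoacetate, via keto acid 10 (not isolated)
Conditions: SeO2, pyridine, 100 °C; then MeI, K2CO3, DMF, rt
Reagents that add atoms: selenium dioxide (O=[Se]=O); iodomethane (CI)
Why: Riley oxidation should turn the aryl methyl ketone into the aryl glyoxylic acid (the side-chain alkene has no allylic hydrogen to compete), and SN2 methylation of the carboxylate gives the keto ester whose two carbons become C3 and C2.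

Step 8
Reactants: 11 methyl 2-[2-[[2-bromo-4-(methoxymethoxy)phenyl]methoxy]-4-methoxy-3-(methoxymethoxy)-5-(2-methylbut-3-en-2-yl)phenyl]-2-oxoacetate
Product: 13 methyl 2-[2-[[2-bromo-4-(methoxymethoxy)phenyl]methoxy]-4-methoxy-3-(methoxymethoxy)-5-(2-methylbut-3-en-2-yl)phenyl]-2-diazoacetate, via tosylhydrazone 12 (not isolated)
Conditions: TsNHNH2, toluene, 70 °C; then DBU, CH2Cl2, rt
Reagents that add atoms: 4-methylbenzenesulfonohydrazide (Cc1ccc(S(=O)(=O)NN)cc1)
Why: Condensation at the ketone gives the tosylhydrazone, and base-induced loss of sulfinate (Bamford–Stevens-type diazo formation) should give the stable donor/acceptor aryldiazoacetate.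

Step 9
Reactants: 13 methyl 2-[2-[[2-bromo-4-(methoxymethoxy)phenyl]methoxy]-4-methoxy-3-(methoxymethoxy)-5-(2-methylbut-3-en-2-yl)phenyl]-2-diazoacetate
Product: 14 methyl (2S,3R)-2-[2-bromo-4-(methoxymethoxy)phenyl]-6-methoxy-7-(methoxymethoxy)-5-(2-methylbut-3-en-2-yl)-2,3-dihydro-1-benzofuran-3-carboxylate
Conditions: dirhodium tetrakis[N-phthaloyl-(R)-tert-leucinate], Rh2(R-PTTL)4 (2 mol %), toluene, −60 °C, slow addition of 13
Reagents that add atoms: none
Why: The dirhodium carboxylate should decompose the diazo ester to a donor/acceptor rhodium carbene at C3, which inserts into one C–H bond of the C4 methylene through a concerted, hydride-transfer-like three-centre transition state. The closest known reaction type is the enantioselective intramolecular 1,5 C–H insertion of 2-(benzyloxy)aryl diazoacetates to cis-2-aryl-2,3-dihydrobenzofuran-3-carboxylates under amino-acid-derived dirhodium carboxylates. One ring is closed, the five-membered dihydrofuran ring (O–C2'–C1'–C3–C4), by 1,5-insertion; it is a temporary ring that carries the new C3–C4 bond. C3 is set by the chiral carboxylate ligands, which expose one face of the carbene to the C–H bond; C4 is set cis to C3 by the insertion geometry, is needed only for the later cis ring fusion and is erased in step 12. The step needs chemoselectivity for this C–H bond over intermolecular cyclopropanation of the vinyl group and carbene dimerization; the 1,5 relation and the activation of C4–H by the ether oxygen and by the para-oxygenated ring A should secure it, helped by slow addition, and the acetal CH2 groups cannot reach the carbene.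

Step 10
Reactants: 14 methyl (2S,3R)-2-[2-bromo-4-(methoxymethoxy)phenyl]-6-methoxy-7-(methoxymethoxy)-5-(2-methylbut-3-en-2-yl)-2,3-dihydro-1-benzofuran-3-carboxylate
Product: 15 [(2S,3S)-2-[2-bromo-4-(methoxymethoxy)phenyl]-6-methoxy-7-(methoxymethoxy)-5-(2-methylbut-3-en-2-yl)-2,3-dihydro-1-benzofuran-3-yl]methanol
Conditions: LiAlH4, THF, −20 °C
Reagents that add atoms: none
Why: Hydride reduction of the ester at low temperature should be faster than enolization, so the cis alcohol forms without epimerization at C3 (the descriptor changes only through the priority rules), and the aryl bromide, acetals and alkene are inert.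

Step 11
Reactants: 15 [(2S,3S)-2-[2-bromo-4-(methoxymethoxy)phenyl]-6-methoxy-7-(methoxymethoxy)-5-(2-methylbut-3-en-2-yl)-2,3-dihydro-1-benzofuran-3-yl]methanol
Product: 16 (6aS,11aS)-9-methoxy-3,10-bis(methoxymethoxy)-8-(2-methylbut-3-en-2-yl)-6a,11a-dihydro-6H-[1]benzofuro[3,2-c]chromene
Conditions: Pd(OAc)2 (cat.), 2-(di-tert-butylphosphino)-1,1'-binaphthyl, Cs2CO3, toluene, 70 °C
Reagents that add atoms: none
Why: Palladium-catalysed intramolecular C–O coupling (Buchwald–Hartwig etherification) of the primary alkoxide with the ortho aryl bromide should close the pyran ring (O1–C2), a six-membered closure that the cis arrangement of aryl and CH2OH groups allows, to give the cis-fused pterocarpan.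

Step 12
Reactants: 16 (6aS,11aS)-9-methoxy-3,10-bis(methoxymethoxy)-8-(2-methylbut-3-en-2-yl)-6a,11a-dihydro-6H-[1]benzofuro[3,2-c]chromene
Product: 17 6-[(3S)-7-(methoxymethoxy)-3,4-dihydro-2H-chromen-3-yl]-3-methoxy-2-(methoxymethoxy)-4-(2-methylbut-3-en-2-yl)phenol
Conditions: Li, liquid NH3/THF, −78 °C; then NH4Cl
Reagents that add atoms: none
Why: Dissolving-metal reduction (Birch-type cleavage of a benzyl aryl ether) should break only the benzylic C4–O bond to give C4H2 and the C2' phenol, while C3 is not involved and keeps its configuration and the isolated terminal alkene is not reduced.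

Step 13
Reactants: 17 6-[(3S)-7-(methoxymethoxy)-3,4-dihydro-2H-chromen-3-yl]-3-methoxy-2-(methoxymethoxy)-4-(2-methylbut-3-en-2-yl)phenol
Product: 18 (3S)-3-[2,4-dimethoxy-3-(methoxymethoxy)-5-(2-methylbut-3-en-2-yl)phenyl]-7-(methoxymethoxy)-3,4-dihydro-2H-chromene
Conditions: MeI, K2CO3, DMF, rt
Reagents that add atoms: iodomethane (CI)
Why: Williamson methylation of the only free phenol should give the C2' methyl ether of the target.

Step 14
Reactants: 18 (3S)-3-[2,4-dimethoxy-3-(methoxymethoxy)-5-(2-methylbut-3-en-2-yl)phenyl]-7-(methoxymethoxy)-3,4-dihydro-2H-chromene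
Product: 19 (3S)-3-[3-hydroxy-2,4-dimethoxy-5-(2-methylbut-3-en-2-yl)phenyl]-3,4-dihydro-2H-chromen-7-ol
Conditions: HCl (cat.), MeOH, 40 °C
Reagents that add atoms: none
Why: Acid-catalysed acetal exchange with methanol should remove both MOM groups under conditions mild enough for the monosubstituted alkene and the benzylic stereocenter.

**Compound list**
1 | 2-bromo-4-hydroxybenzaldehyde | O=Cc1ccc(O)cc1Br | starting material
2 | 2-bromo-4-(methoxymethoxy)benzaldehyde | O=Cc1ccc(OCOC)cc1Br | intermediate
3 | [2-bromo-4-(methoxymethoxy)phenyl]methanol | OCc1ccc(OCOC)cc1Br | intermediate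
4 | 1-(2,3-dihydroxy-4-methoxyphenyl)ethanone | CC(=O)c1ccc(OC)c(O)c1O | starting material
5 | 1-[2-hydroxy-4-methoxy-3-(methoxymethoxy)phenyl]ethanone | CC(=O)c1ccc(OC)c(OCOC)c1O | intermediate
6 | 1-[5-bromo-2-hydroxy-4-methoxy-3-(methoxymethoxy)phenyl]ethanone | CC(=O)c1cc(Br)c(OC)c(OCOC)c1O | intermediate
7 | 4,4,5,5-tetramethyl-2-(3-methylbut-2-en-1-yl)-1,3,2-dioxaborolane (prenylboronic acid pinacol ester) | CC(C)=CCB1OC(C)(C)C(C)(C)O1 | starting material
8 | 1-[2-hydroxy-4-methoxy-3-(methoxymethoxy)-5-(2-methylbut-3-en-2-yl)phenyl]ethanone | CC(=O)c1cc(C(C)(C)C=C)c(OC)c(OCOC)c1O | intermediate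
9 | 1-[2-[[2-bromo-4-(methoxymethoxy)phenyl]methoxy]-4-methoxy-3-(methoxymethoxy)-5-(2-methylbut-3-en-2-yl)phenyl]ethanone | CC(=O)c1cc(C(C)(C)C=C)c(OC)c(OCOC)c1OCc1ccc(OCOC)cc1Br | intermediate
10 | 2-[2-[[2-bromo-4-(methoxymethoxy)phenyl]methoxy]-4-methoxy-3-(methoxymethoxy)-5-(2-methylbut-3-en-2-yl)phenyl]-2-oxoacetic acid | OC(=O)C(=O)c1cc(C(C)(C)C=C)c(OC)c(OCOC)c1OCc1ccc(OCOC)cc1Br | intermediate
11 | methyl 2-[2-[[2-bromo-4-(methoxymethoxy)phenyl]methoxy]-4-methoxy-3-(methoxymethoxy)-5-(2-methylbut-3-en-2-yl)phenyl]-2-oxoacetate | COC(=O)C(=O)c1cc(C(C)(C)C=C)c(OC)c(OCOC)c1OCc1ccc(OCOC)cc1Br | intermediate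
12 | methyl 2-[2-[[2-bromo-4-(methoxymethoxy)phenyl]methoxy]-4-methoxy-3-(methoxymethoxy)-5-(2-methylbut-3-en-2-yl)phenyl]-2-[(4-methylphenyl)sulfonylhydrazinylidene]acetate | COC(=O)C(=NNS(=O)(=O)c1ccc(C)cc1)c1cc(C(C)(C)C=C)c(OC)c(OCOC)c1OCc1ccc(OCOC)cc1Br | intermediate
13 | methyl 2-[2-[[2-bromo-4-(methoxymethoxy)phenyl]methoxy]-4-methoxy-3-(methoxymethoxy)-5-(2-methylbut-3-en-2-yl)phenyl]-2-diazoacetate | COC(=O)C(=[N+]=[N-])c1cc(C(C)(C)C=C)c(OC)c(OCOC)c1OCc1ccc(OCOC)cc1Br | intermediate
14 | methyl (2S,3R)-2-[2-bromo-4-(methoxymethoxy)phenyl]-6-methoxy-7-(methoxymethoxy)-5-(2-methylbut-3-en-2-yl)-2,3-dihydro-1-benzofuran-3-carboxylate (cis) | COC(=O)[C@H]1[C@@H](c2ccc(OCOC)cc2Br)Oc2c1cc(C(C)(C)C=C)c(OC)c2OCOC | intermediate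
15 | [(2S,3S)-2-[2-bromo-4-(methoxymethoxy)phenyl]-6-methoxy-7-(methoxymethoxy)-5-(2-methylbut-3-en-2-yl)-2,3-dihydro-1-benzofuran-3-yl]methanol (cis) | OC[C@H]1[C@@H](c2ccc(OCOC)cc2Br)Oc2c1cc(C(C)(C)C=C)c(OC)c2OCOC | intermediate
16 | (6aS,11aS)-9-methoxy-3,10-bis(methoxymethoxy)-8-(2-methylbut-3-en-2-yl)-6a,11a-dihydro-6H-[1]benzofuro[3,2-c]chromene (cis-pterocarpan) | O1C[C@@H]2c3cc(C(C)(C)C=C)c(OC)c(OCOC)c3O[C@@H]2c2ccc(OCOC)cc12 | intermediate
17 | 6-[(3S)-7-(methoxymethoxy)-3,4-dihydro-2H-chromen-3-yl]-3-methoxy-2-(methoxymethoxy)-4-(2-methylbut-3-en-2-yl)phenol | C=CC(C)(C)c1cc([C@H]2COc3cc(OCOC)ccc3C2)c(O)c(OCOC)c1OC | intermediate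
18 | (3S)-3-[2,4-dimethoxy-3-(methoxymethoxy)-5-(2-methylbut-3-en-2-yl)phenyl]-7-(methoxymethoxy)-3,4-dihydro-2H-chromene | C=CC(C)(C)c1cc([C@H]2COc3cc(OCOC)ccc3C2)c(OC)c(OCOC)c1OC | intermediate
19 | (3S)-3-[3-hydroxy-2,4-dimethoxy-5-(2-methylbut-3-en-2-yl)phenyl]-3,4-dihydro-2H-chromen-7-ol | C=CC(C)(C)c1cc([C@H]2COc3cc(O)ccc3C2)c(OC)c(O)c1OC | target

**Step count**
Total: 14 steps. Longest linear sequence: 12 steps (steps 3 to 14, from 4); steps 1 and 2 form the side branch that joins in step 6.

**Steps most likely to fail**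

Step 5. The allyl palladium intermediate may isomerize (sigma–pi–sigma) before reductive elimination, which would attach the primary carbon and give the linear 3-methylbut-2-enyl isomer. The fallback leaves out steps 4 and 5 and sets out from 5. Palladium-catalysed O-allylation with methyl 2-methylbut-3-en-2-yl carbonate (Pd(PPh3)4, THF, 0 °C; Tsuji–Trost) should give the aryl tert-allyl ether F1. Heating F1 (N,N-diethylaniline, about 150 °C) should cause an aromatic Claisen rearrangement to a blocked ortho position followed by a Cope rearrangement (para-Claisen). The allyl unit, inverted twice, arrives at C5' as the 1,1-dimethylallyl group and the chelated phenol is restored, so the fallback comes back to the route at 8.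

Step 9. On this crowded substrate the two faces of the carbene may be poorly differentiated, which would lower the enantiomeric purity of 14. The fallback sets out from the crude keto acid 10. Esterification with (R)-pantolactone (DCC, DMAP, CH2Cl2) gives the pantolactonyl keto ester F2, which is converted through the pantolactonyl tosylhydrazone F3 (TsNHNH2) into the pantolactonyl diazo ester F4 (DBU). The insertion is run with the same dirhodium catalyst or its mirror image, whichever pairs better with the auxiliary, and gives the pantolactonyl dihydrobenzofuran ester F5. The material with the wrong configuration at C3 is now a diastereomer and is removed by chromatography or crystallization. LiAlH4 (THF, −20 °C) then cleaves the auxiliary, and the fallback comes back to the route at 15.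

Step 11. The alkoxo-palladium intermediate may undergo beta-hydride elimination, which would oxidize the primary alcohol and reduce the aryl bromide instead of forming the ether. The fallback sets out from 15. Miyaura borylation (B2pin2, Pd(dppf)Cl2, KOAc, dioxane, 80 °C) gives the arylboronate F6, and oxidation (NaBO3, THF/H2O, rt) gives the phenol F7. Mitsunobu cyclization (PPh3, DIAD, THF) of the phenol onto the primary alcohol then closes the pyran ring, and the fallback comes back to the route at 16.

**Further compounds**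
F1 | step 5 | 1-[4-methoxy-3-(methoxymethoxy)-2-(2-methylbut-3-en-2-yloxy)phenyl]ethanone | CC(=O)c1ccc(OC)c(OCOC)c1OC(C)(C)C=C
F2 | step 9 | (3R)-4,4-dimethyl-2-oxooxolan-3-yl 2-[2-[[2-bromo-4-(methoxymethoxy)phenyl]methoxy]-4-methoxy-3-(methoxymethoxy)-5-(2-methylbut-3-en-2-yl)phenyl]-2-oxoacetate | CC1(C)COC(=O)[C@@H]1OC(=O)C(=O)c1cc(C(C)(C)C=C)c(OC)c(OCOC)c1OCc1ccc(OCOC)cc1Br
F3 | step 9 | (3R)-4,4-dimethyl-2-oxooxolan-3-yl 2-[2-[[2-bromo-4-(methoxymethoxy)phenyl]methoxy]-4-methoxy-3-(methoxymethoxy)-5-(2-methylbut-3-en-2-yl)phenyl]-2-[(4-methylphenyl)sulfonylhydrazinylidene]acetate | CC1(C)COC(=O)[C@@H]1OC(=O)C(=NNS(=O)(=O)c1ccc(C)cc1)c1cc(C(C)(C)C=C)c(OC)c(OCOC)c1OCc1ccc(OCOC)cc1Br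
F4 | step 9 | (3R)-4,4-dimethyl-2-oxooxolan-3-yl 2-[2-[[2-bromo-4-(methoxymethoxy)phenyl]methoxy]-4-methoxy-3-(methoxymethoxy)-5-(2-methylbut-3-en-2-yl)phenyl]-2-diazoacetate | CC1(C)COC(=O)[C@@H]1OC(=O)C(=[N+]=[N-])c1cc(C(C)(C)C=C)c(OC)c(OCOC)c1OCc1ccc(OCOC)cc1Br
F5 | step 9 | (3R)-4,4-dimethyl-2-oxooxolan-3-yl (2S,3R)-2-[2-bromo-4-(methoxymethoxy)phenyl]-6-methoxy-7-(methoxymethoxy)-5-(2-methylbut-3-en-2-yl)-2,3-dihydro-1-benzofuran-3-carboxylate | CC1(C)COC(=O)[C@@H]1OC(=O)[C@H]1[C@@H](c2ccc(OCOC)cc2Br)Oc2c1cc(C(C)(C)C=C)c(OC)c2OCOC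
F6 | step 11 | [(2S,3S)-6-methoxy-7-(methoxymethoxy)-2-[4-(methoxymethoxy)-2-(4,4,5,5-tetramethyl-1,3,2-dioxaborolan-2-yl)phenyl]-5-(2-methylbut-3-en-2-yl)-2,3-dihydro-1-benzofuran-3-yl]methanol | OC[C@H]1[C@@H](c2ccc(OCOC)cc2B2OC(C)(C)C(C)(C)O2)Oc2c1cc(C(C)(C)C=C)c(OC)c2OCOC
F7 | step 11 | 2-[(2S,3S)-3-(hydroxymethyl)-6-methoxy-7-(methoxymethoxy)-5-(2-methylbut-3-en-2-yl)-2,3-dihydro-1-benzofuran-2-yl]-5-(methoxymethoxy)phenol | OC[C@H]1[C@@H](c2ccc(OCOC)cc2O)Oc2c1cc(C(C)(C)C=C)c(OC)c2OCOC
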